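Numbering: five-membered ring C1(CH3)–C2(OAc)–C3–C4(OH)(iPr)–C5; seven-membered ring C5–C6(OAr)–C7=C8(CH3)–C9(=O)–C10–C1. The seven-membered ring is cut at C1–C10 and C7–C8 into a diene C1=C5–C6=C7 (ring alkene plus vinyl group of a 3-methylcyclopentenone that holds the C2 oxygen stereocentre) and an oxygenated vinylcarbene C8–C9–C10. One rhodium-catalysed cyclopropanation/Cope cascade forms both bonds, closes the seven-membered ring and sets quaternary C1; the C4 enone and the masked C8/C9 β-keto ester it leaves are the handles for the rest. The precursor is (S)-4-silyloxy-3-methyl-2-vinylcyclopent-2-enone.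

Key step: step 7

Conventions: the bicyclo[5.3.0]decane core is called hydroazulene and carries the numbering above in all names. β is the face of the C1 methyl group; the target has C2–O β, C4–OH β, C4–iPr α, C5–H α and C6–O α. TBSO = tert-butyldimethylsilyloxy. C8 is an epimeric mixture from 13 to 23 and is erased in step 16.
Assumption: Rh2(R-PTAD)4, dirhodium tetrakis[(R)-(1-adamantyl)(phthalimido)acetate], is taken to be the catalyst enantiomer that gives cyclopropane 10 with C6 R and C8 S (the sense Rh2(S-DOSP)4 shows with styrene); if a test reaction shows the opposite sense, the S catalyst is used.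
Assumption: 1 and 19 are taken as purchasable.

Step 1
Reactants: 1 (S)-4-(tert-butyldimethylsilyloxy)cyclopent-2-en-1-one
Product: 2 (3S,4S)-4-(tert-butyldimethylsilyloxy)-3-methyl-1-(trimethylsilyloxy)cyclopent-1-ene
Conditions: Me2CuLi (from MeLi and CuI), Me3SiCl, Et2O/THF, −78 °C; Et3N, pentane, aq. NaHCO3 work-up
Reagents that add atoms: lithium dimethylcuprate, [Li+].C[Cu-]C; chlorotrimethylsilane, C[Si](C)(C)Cl
Why: Chlorosilane-accelerated conjugate addition of the Gilman cuprate places the methyl group trans to the silyloxy group (a centre erased in step 2) and the enolate is silylated before it can expel the β-silyloxy group, so the oxygen-bearing stereocentre is carried through unchanged.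

Step 2
Reactants: 2 (3S,4S)-4-(tert-butyldimethylsilyloxy)-3-methyl-1-(trimethylsilyloxy)cyclopent-1-ene
Product: 3 (S)-4-(tert-butyldimethylsilyloxy)-3-methylcyclopent-2-en-1-one
Conditions: Pd(OAc)2 (1.0 equiv), MeCN, rt
Reagents that add atoms: none
Why: Saegusa–Ito oxidation, in which Pd(OAc)2 palladates the silyl enol ether at its α-carbon and β-hydride elimination of the hydrogen on the methyl-bearing carbon restores the enone with the methyl group now on the β-carbon, without touching the silyloxy stereocentre.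

Step 3
Reactants: 3 (S)-4-(tert-butyldimethylsilyloxy)-3-methylcyclopent-2-en-1-one
Product: 4 (S)-4-(tert-butyldimethylsilyloxy)-2-iodo-3-methylcyclopent-2-en-1-one
Conditions: I2, pyridine/CH2Cl2 (1:1), 0 °C → rt
Reagents that add atoms: iodine, II
Why: Pyridine-mediated α-iodination of an enone (conjugate addition of pyridine, iodination of the enolate, elimination) places iodine on the only vinylic C–H and is established for 3-substituted and 4-silyloxy cyclopentenones.

Step 4
Reactants: 4 (S)-4-(tert-butyldimethylsilyloxy)-2-iodo-3-methylcyclopent-2-en-1-one; 5 tributyl(vinyl)stannane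
Product: 6 (S)-4-(tert-butyldimethylsilyloxy)-3-methyl-2-vinylcyclopent-2-en-1-one
Conditions: Pd2(dba)3 (2.5 mol %), AsPh3 (10 mol %), CuI (10 mol %), NMP, rt; used without storage
Reagents that add atoms: none
Why: Stille coupling of the electron-poor vinyl iodide with the vinylstannane under ligand- and copper-accelerated conditions at room temperature installs the vinyl group without disturbing the base-sensitive β-silyloxy enone.

Step 5
Reactants: 7 methyl acetoacetate
Product: 8 methyl 2-diazo-3-oxobutanoate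
Conditions: 4-acetamidobenzenesulfonyl azide, Et3N, MeCN, 0 °C → rt
Reagents that add atoms: 4-acetamidobenzenesulfonyl azide, CC(=O)Nc1ccc(cc1)S(=O)(=O)N=[N+]=[N-]
Why: Regitz diazo transfer from the sulfonyl azide to the doubly activated methylene group.

Step 6
Reactants: 8 methyl 2-diazo-3-oxobutanoate
Product: 9 methyl 3-(tert-butyldimethylsilyloxy)-2-diazobut-3-enoate
Conditions: tert-butyldimethylsilyl triflate, Et3N, CH2Cl2, 0 °C
Reagents that add atoms: tert-butyldimethylsilyl trifluoromethanesulfonate, CC(C)(C)[Si](C)(C)OS(=O)(=O)C(F)(F)F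
Why: O-Silylation of the acetyl group via its enolate (silyl triflate with amine base) gives the 2-siloxyvinyl diazoacetate, the donor/acceptor carbene precursor.

Step 7
Reactants: 6 (S)-4-(tert-butyldimethylsilyloxy)-3-methyl-2-vinylcyclopent-2-en-1-one; 9 methyl 3-(tert-butyldimethylsilyloxy)-2-diazobut-3-enoate
Product: 11 methyl 2β,9-bis(TBSO)-1β-methyl-4-oxo-Δ5,Δ8-hydroazulene-8-carboxylate, via cis-divinylcyclopropane 10 (not isolated)
Conditions: Rh2(R-PTAD)4 (2 mol %), 9 (2 equiv, added over 3 h), hexanes, rt; then toluene, 100 °C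
Reagents that add atoms: none
Why: The divalent rhodium carbene formed from 9 with loss of N2 adds to the terminal vinyl group of 6 (forming C7–C8 and, transiently, C6–C8) with the siloxyvinyl group cis to the cyclopentenyl group, and on heating the cis-divinylcyclopropane 10 undergoes a boat [3,3] shift that forms C10–C1 while cleaving C6–C8. The closest known reaction type is the dirhodium-catalysed tandem cyclopropanation/Cope rearrangement (formal 4+3 cycloaddition) of siloxyvinyl diazoacetates with 1-vinylcycloalkenes, which is known to create angular methyl quaternary centres. The seven-membered ring is closed by this concerted sigmatropic ring expansion of the cyclopropane, which forces both new π bonds (C5=C6 and C8=C9) to be cis and keeps the C4 carbonyl outside the boat. The one new stereocentre that survives, C1, is relayed from the catalyst-set configuration of 10 (C6 R, C8 S) through the boat, so that C10 bonds to the face of C1 anti to the C2 silyloxy group (matched pairing of substrate and catalyst). The step needs site selectivity for the vinyl group, cis diastereoselectivity in the cyclopropanation and face selectivity at C1: the first follows because the ring alkene is tetrasubstituted and the C4 acyl group sits on the nodal carbon of the developing allyl cation (so the vinyl group is only mildly deactivated), the second is inherent to donor/acceptor carbenes, and the third comes from Rh2(R-PTAD)4 reinforced by the silyloxy group. Heating is required because the C1 methyl group is the Z substituent that points into the boat, and the step is driven by release of ring strain and by conjugation of the new C5=C6 bond with the C4 ketone.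

Step 8
Reactants: 11 methyl 2β,9-bis(TBSO)-1β-methyl-4-oxo-Δ5,Δ8-hydroazulene-8-carboxylate
Product: 13 methyl 2β-(TBSO)-1β,8-dimethyl-4,9-dioxo-Δ5-hydroazulene-8-carboxylate, via tetrabutylammonium C9 enolate 12 (not isolated)
Conditions: Bu4NF (1.05 equiv), MeI (5 equiv), THF, −78 → 0 °C
Reagents that add atoms: iodomethane, CI
Why: Fluoride-triggered alkylation of a silyl enol ether, in which fluoride removes the enol silyl group far faster than the hindered secondary C2 silyl ether and the naked β-keto ester enolate is C-methylated by MeI at C8, the new C8 centre being of no consequence because it is erased in step 16.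

Step 9
Reactants: 13 methyl 2β-(TBSO)-1β,8-dimethyl-4,9-dioxo-Δ5-hydroazulene-8-carboxylate
Product: 14 2β-(TBSO)-1β,8-dimethyl-Δ5-hydroazulene-4,9-dione
Conditions: LiCl, H2O (2 equiv), DMSO, 130 °C
Reagents that add atoms: none
Why: Krapcho dealkoxycarbonylation, in which chloride demethylates the ester by SN2 attack, the β-keto carboxylate loses CO2 and water protonates the enolate under near-neutral conditions that spare the β-silyloxy enone, leaving C8 as an epimeric CH(CH3).

Step 10
Reactants: 14 2β-(TBSO)-1β,8-dimethyl-Δ5-hydroazulene-4,9-dione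
Product: 15 9,9-ethylenedioxy-2β-(TBSO)-1β,8-dimethyl-Δ5-hydroazulen-4-one
Conditions: Me3SiOCH2CH2OSiMe3, Me3SiOSO2CF3 (5 mol %), CH2Cl2, −78 → −20 °C; pyridine quench
Reagents that add atoms: 1,2-bis(trimethylsilyloxy)ethane, C[Si](C)(C)OCCO[Si](C)(C)C
Why: Silyl-triflate-catalysed ketalisation with the bis-silyl ether of ethylene glycol at low temperature is selective for the saturated C9 ketone over the conjugated and more hindered C4 enone and does not cleave the silyl ether.

Step 11
Reactants: 15 9,9-ethylenedioxy-2β-(TBSO)-1β,8-dimethyl-Δ5-hydroazulen-4-one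
Product: 16 9,9-ethylenedioxy-4α-isopropyl-2β-(TBSO)-1β,8-dimethyl-Δ5-hydroazulen-4β-ol
Conditions: iPrMgCl, CeCl3 (anhydrous), THF, −78 → −40 °C; then H2O
Reagents that add atoms: isopropylmagnesium chloride, CC(C)[Mg]Cl
Why: Organocerium 1,2-addition, which suppresses enolisation toward C3 (and with it loss of the C2 silyloxy group), β-hydride reduction and 1,4-addition, delivers isopropyl to the C4 carbonyl from the α face, anti to the C2 silyloxy and C1 methyl groups, so that the C4 hydroxyl is β.

Step 12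
Reactants: 16 9,9-ethylenedioxy-4α-isopropyl-2β-(TBSO)-1β,8-dimethyl-Δ5-hydroazulen-4β-ol
Product: 18 9,9-ethylenedioxy-4α-isopropyl-2β-(TBSO)-1β,8-dimethyl-5αH-hydroazulene-4β,6α-diol, via C6α-borane 17 (not isolated)
Conditions: BH3·THF (3 equiv), THF, 0 °C → rt; then NaOH, H2O2, 0 °C → rt
Reagents that add atoms: hydrogen peroxide, OO
Why: Hydroboration–oxidation, in which boron adds to the less substituted C6 and hydrogen to C5 in one syn event from the α face, anti to the C1 methyl group and to the allylic C4–O bond, and oxidation with retention gives C6–OH α and C5–H α (trans ring fusion) at a stage where C5 can no longer epimerise.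

Step 13
Reactants: 18 9,9-ethylenedioxy-4α-isopropyl-2β-(TBSO)-1β,8-dimethyl-5αH-hydroazulene-4β,6α-diol; 19 4-acetoxybenzoyl chloride
Product: 20 6α-(4-acetoxybenzoyloxy)-9,9-ethylenedioxy-4α-isopropyl-2β-(TBSO)-1β,8-dimethyl-5αH-hydroazulen-4β-ol
Conditions: Et3N, 4-dimethylaminopyridine (cat.), CH2Cl2, 0 °C → rt
Reagents that add atoms: none
Why: 4-Dimethylaminopyridine-catalysed acylation by the acid chloride takes the secondary C6 alcohol only, the tertiary C4 alcohol being inert under these conditions.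

Step 14
Reactants: 20 6α-(4-acetoxybenzoyloxy)-9,9-ethylenedioxy-4α-isopropyl-2β-(TBSO)-1β,8-dimethyl-5αH-hydroazulen-4β-ol
Product: 22 6α-(4-acetoxybenzoyloxy)-2β,4β-dihydroxy-4α-isopropyl-1β,8-dimethyl-5αH-hydroazulen-9-one, via 2β-alcohol ketal 21 (not isolated)
Conditions: HF (48% aq.), MeCN, 0 °C → rt
Reagents that add atoms: water, O
Why: Aqueous HF cleaves the hindered secondary silyl ether and then hydrolyses the dioxolane, while the aryl acetate, the benzoate and the (no longer allylic) tertiary alcohol tolerate this mild acidity.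

Step 15
Reactants: 22 6α-(4-acetoxybenzoyloxy)-2β,4β-dihydroxy-4α-isopropyl-1β,8-dimethyl-5αH-hydroazulen-9-one
Product: 23 2β-acetoxy-6α-(4-acetoxybenzoyloxy)-4β-hydroxy-4α-isopropyl-1β,8-dimethyl-5αH-hydroazulen-9-one
Conditions: Ac2O, pyridine, 4-dimethylaminopyridine (cat.), CH2Cl2, rt
Reagents that add atoms: acetic anhydride, CC(=O)OC(C)=O
Why: Nucleophile-catalysed acetylation of the secondary C2 alcohol, the tertiary C4 alcohol not reacting at room temperature.

Step 16
Reactants: 23 2β-acetoxy-6α-(4-acetoxybenzoyloxy)-4β-hydroxy-4α-isopropyl-1β,8-dimethyl-5αH-hydroazulen-9-one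
Product: 24 2β-acetoxy-6α-(4-acetoxybenzoyloxy)-4β-hydroxy-4α-isopropyl-1β,8-dimethyl-5αH-Δ7-hydroazulen-9-one
Conditions: IBX (2-iodoxybenzoic acid, 2.5 equiv), DMSO, 70 °C
Reagents that add atoms: none
Why: IBX dehydrogenation of the ketone through its enol can only desaturate C7–C8, because C1 next to C10 bears no hydrogen, and it converges both C8 epimers on the 8-methyl enone.

Step 17
Reactants: 24 2β-acetoxy-6α-(4-acetoxybenzoyloxy)-4β-hydroxy-4α-isopropyl-1β,8-dimethyl-5αH-Δ7-hydroazulen-9-one
Product: 25 2β-acetoxy-4β-hydroxy-6α-(4-hydroxybenzoyloxy)-4α-isopropyl-1β,8-dimethyl-5αH-Δ7-hydroazulen-9-one (target)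
Conditions: NH4OAc, MeOH/H2O (4:1), rt
Reagents that add atoms: none
Why: Ammonium acetate in aqueous methanol cleaves phenolic acetates selectively (the phenoxide is by far the best leaving group), leaving the C2 acetate, the C6 benzoate and the γ-acyloxy enone intact.

Compound list
1 | (S)-4-(tert-butyldimethylsilyloxy)cyclopent-2-en-1-one | CC(C)(C)[Si](C)(C)O[C@H]1CC(=O)C=C1 | starting material
2 | (3S,4S)-4-(tert-butyldimethylsilyloxy)-3-methyl-1-(trimethylsilyloxy)cyclopent-1-ene (methyl trans to TBSO) | C[C@H]1C=C(O[Si](C)(C)C)C[C@@H]1O[Si](C)(C)C(C)(C)C | intermediate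
3 | (S)-4-(tert-butyldimethylsilyloxy)-3-methylcyclopent-2-en-1-one | CC(C)(C)[Si](C)(C)O[C@H]1CC(=O)C=C1C | intermediate
4 | (S)-4-(tert-butyldimethylsilyloxy)-2-iodo-3-methylcyclopent-2-en-1-one | CC(C)(C)[Si](C)(C)O[C@H]1CC(=O)C(I)=C1C | intermediate
5 | tributyl(vinyl)stannane | C=C[Sn](CCCC)(CCCC)CCCC | starting material
6 | (S)-4-(tert-butyldimethylsilyloxy)-3-methyl-2-vinylcyclopent-2-en-1-one | CC(C)(C)[Si](C)(C)O[C@H]1CC(=O)C(C=C)=C1C | intermediate
7 | methyl acetoacetate | COC(=O)CC(C)=O | starting material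
8 | methyl 2-diazo-3-oxobutanoate | COC(=O)C(=[N+]=[N-])C(C)=O | intermediate
9 | methyl 3-(tert-butyldimethylsilyloxy)-2-diazobut-3-enoate | COC(=O)C(=[N+]=[N-])C(=C)O[Si](C)(C)C(C)(C)C | intermediate
10 | cis-divinylcyclopropane: methyl (1S,2R)-1-[1-(TBSO)vinyl]-2-[(3S)-3-(TBSO)-2-methyl-5-oxocyclopent-1-en-1-yl]cyclopropane-1-carboxylate (C8 S, C6 R in target numbering) | COC(=O)[C@@]1(C(=C)O[Si](C)(C)C(C)(C)C)C[C@@H]1C2=C(C)[C@@H](O[Si](C)(C)C(C)(C)C)CC2=O | intermediate
11 | methyl 2β,9-bis(TBSO)-1β-methyl-4-oxo-Δ5,Δ8-hydroazulene-8-carboxylate | CC(C)(C)[Si](C)(C)O[C@H]1CC(=O)C2=CCC(C(=O)OC)=C(O[Si](C)(C)C(C)(C)C)C[C@]12C | intermediate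
12 | tetrabutylammonium C9 enolate of the C8 methyl ester | CC(C)(C)[Si](C)(C)O[C@H]1CC(=O)C2=CCC(C(=O)OC)=C([O-])C[C@]12C.CCCC[N+](CCCC)(CCCC)CCCC | intermediate
13 | methyl 2β-(TBSO)-1β,8-dimethyl-4,9-dioxo-Δ5-hydroazulene-8-carboxylate (C8 epimers) | CC(C)(C)[Si](C)(C)O[C@H]1CC(=O)C2=CCC(C)(C(=O)OC)C(=O)C[C@]12C | intermediate
14 | 2β-(TBSO)-1β,8-dimethyl-Δ5-hydroazulene-4,9-dione (C8 epimers) | CC(C)(C)[Si](C)(C)O[C@H]1CC(=O)C2=CCC(C)C(=O)C[C@]12C | intermediate
15 | 9,9-ethylenedioxy-2β-(TBSO)-1β,8-dimethyl-Δ5-hydroazulen-4-one | CC(C)(C)[Si](C)(C)O[C@H]1CC(=O)C2=CCC(C)C3(OCCO3)C[C@]12C | intermediate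
16 | 9,9-ethylenedioxy-4α-isopropyl-2β-(TBSO)-1β,8-dimethyl-Δ5-hydroazulen-4β-ol | CC(C)(C)[Si](C)(C)O[C@H]1C[C@](O)(C(C)C)C2=CCC(C)C3(OCCO3)C[C@]12C | intermediate
17 | C6α-borane of 16 (5α-H; drawn as the monoalkylborane) | CC(C)(C)[Si](C)(C)O[C@H]1C[C@](O)(C(C)C)[C@H]2[C@H](B)CC(C)C3(OCCO3)C[C@]12C | intermediate
18 | 9,9-ethylenedioxy-4α-isopropyl-2β-(TBSO)-1β,8-dimethyl-5αH-hydroazulene-4β,6α-diol | CC(C)(C)[Si](C)(C)O[C@H]1C[C@](O)(C(C)C)[C@H]2[C@H](O)CC(C)C3(OCCO3)C[C@]12C | intermediate
19 | 4-acetoxybenzoyl chloride | CC(=O)Oc1ccc(cc1)C(Cl)=O | starting material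
20 | 6α-(4-acetoxybenzoyloxy)-9,9-ethylenedioxy-4α-isopropyl-2β-(TBSO)-1β,8-dimethyl-5αH-hydroazulen-4β-ol | CC(C)(C)[Si](C)(C)O[C@H]1C[C@](O)(C(C)C)[C@H]2[C@H](OC(=O)c3ccc(OC(C)=O)cc3)CC(C)C4(OCCO4)C[C@]12C | intermediate
21 | 2β-alcohol ketal: 6α-(4-acetoxybenzoyloxy)-9,9-ethylenedioxy-4α-isopropyl-1β,8-dimethyl-5αH-hydroazulene-2β,4β-diol | O[C@H]1C[C@](O)(C(C)C)[C@H]2[C@H](OC(=O)c3ccc(OC(C)=O)cc3)CC(C)C4(OCCO4)C[C@]12C | intermediate
22 | 6α-(4-acetoxybenzoyloxy)-2β,4β-dihydroxy-4α-isopropyl-1β,8-dimethyl-5αH-hydroazulen-9-one | O[C@H]1C[C@](O)(C(C)C)[C@H]2[C@H](OC(=O)c3ccc(OC(C)=O)cc3)CC(C)C(=O)C[C@]12C | intermediate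
23 | 2β-acetoxy-6α-(4-acetoxybenzoyloxy)-4β-hydroxy-4α-isopropyl-1β,8-dimethyl-5αH-hydroazulen-9-one | CC(=O)O[C@H]1C[C@](O)(C(C)C)[C@H]2[C@H](OC(=O)c3ccc(OC(C)=O)cc3)CC(C)C(=O)C[C@]12C | intermediate
24 | 2β-acetoxy-6α-(4-acetoxybenzoyloxy)-4β-hydroxy-4α-isopropyl-1β,8-dimethyl-5αH-Δ7-hydroazulen-9-one | CC(=O)O[C@H]1C[C@](O)(C(C)C)[C@H]2[C@H](OC(=O)c3ccc(OC(C)=O)cc3)C=C(C)C(=O)C[C@]12C | intermediate
25 | 2β-acetoxy-4β-hydroxy-6α-(4-hydroxybenzoyloxy)-4α-isopropyl-1β,8-dimethyl-5αH-Δ7-hydroazulen-9-one (C1 S, C2 S, C4 S, C5 R, C6 R) | CC(=O)O[C@H]1C[C@](O)(C(C)C)[C@H]2[C@H](OC(=O)c3ccc(O)cc3)C=C(C)C(=O)C[C@]12C | target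

Total step count: 17. Longest linear sequence: 15 steps (steps 1–4 and 7–17, from 1); steps 5 and 6 form the two-step side branch to 9.

Steps most likely to fail

Step 7 (key step). The carbene may be lost to dimerisation because the carbonyl-bearing diene is too poor a partner, or the hindered Cope step may be outrun by epimerisation of the donor/acceptor cyclopropane. The fallback masks the carbonyl and sets out from 6. Luche reduction (NaBH4, CeCl3·7H2O, MeOH, −78 °C) should give the cis allylic alcohol (1R,4S)-4-(tert-butyldimethylsilyloxy)-3-methyl-2-vinylcyclopent-2-en-1-ol F1. Silylation (Et3SiCl, imidazole, CH2Cl2) gives its triethylsilyl ether F2, an electron-richer 1-vinylcyclopentene. The same Rh2(R-PTAD)4 cascade with 9 then passes through the cis-divinylcyclopropane F3 (not isolated) to the C4-triethylsilyloxy cycloadduct F4. Bu4NF (2.2 equiv) with MeI removes the enol silyl and triethylsilyl groups and methylates C8 through the ammonium enolate F5 (not isolated) to the C4-hydroxy keto ester F6. MnO2 oxidation of the allylic alcohol (CH2Cl2, rt) brings the sequence back to the route at 13.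

Step 12. Borane may add from the β face if the α-isopropyl group at C4 outweighs the C1 methyl group, which would give the cis-fused 6β-alcohol, or the alkene flanked by two quaternary carbons may react too slowly. The fallback sets out from 15, before the isopropyl group is present. Nucleophilic epoxidation (tBuOOH, DBU, CH2Cl2, 0 °C) should give the 5α,6α-epoxy ketone F7 by peroxide attack at C6 of the flat enone. SmI2 (THF/MeOH, −78 °C) cleaves the C5–O bond and the samarium enolate is protonated to the β-hydroxy ketone F8 (C5–H α, C6–OH α), relying on delivery of the proton source by the α-alkoxide. An excess of iPrMgCl/CeCl3 (THF, −78 °C) then adds to C4 from the α face and brings the sequence back to the route at 18.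

Step 16. Enolisation toward the hindered C8 may be slow, and prolonged heating with the oxidant may degrade the substrate. The fallback sets out from 23. PhSeCl in EtOAc (rt), which selenenylates through the more substituted enol, should give the C8 phenylselenide F9. H2O2 with pyridine (CH2Cl2, 0 °C) oxidises it to the selenoxide, whose syn elimination toward C7 brings the sequence back to the route at 24.

Further compounds
F1 | step 7 | (1R,4S)-4-(tert-butyldimethylsilyloxy)-3-methyl-2-vinylcyclopent-2-en-1-ol | CC(C)(C)[Si](C)(C)O[C@H]1C[C@@H](O)C(C=C)=C1C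
F2 | step 7 | triethylsilyl ether of F1 | CC(C)(C)[Si](C)(C)O[C@H]1C[C@@H](O[Si](CC)(CC)CC)C(C=C)=C1C
F3 | step 7 | cis-divinylcyclopropane from F2 and 9 (not isolated) | COC(=O)[C@@]1(C(=C)O[Si](C)(C)C(C)(C)C)C[C@@H]1C2=C(C)[C@@H](O[Si](C)(C)C(C)(C)C)C[C@H]2O[Si](CC)(CC)CC
F4 | step 7 | methyl 2β,9-bis(TBSO)-1β-methyl-4β-(triethylsilyloxy)-Δ5,Δ8-hydroazulene-8-carboxylate | CC(C)(C)[Si](C)(C)O[C@H]1C[C@@H](O[Si](CC)(CC)CC)C2=CCC(C(=O)OC)=C(O[Si](C)(C)C(C)(C)C)C[C@]12C
F5 | step 7 | tetrabutylammonium C9 enolate of the C4β-hydroxy C8 methyl ester (not isolated) | CC(C)(C)[Si](C)(C)O[C@H]1C[C@@H](O)C2=CCC(C(=O)OC)=C([O-])C[C@]12C.CCCC[N+](CCCC)(CCCC)CCCC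
F6 | step 7 | methyl 4β-hydroxy-2β-(TBSO)-1β,8-dimethyl-9-oxo-Δ5-hydroazulene-8-carboxylate | CC(C)(C)[Si](C)(C)O[C@H]1C[C@@H](O)C2=CCC(C)(C(=O)OC)C(=O)C[C@]12C
F7 | step 12 | 5α,6α-epoxy-9,9-ethylenedioxy-2β-(TBSO)-1β,8-dimethylhydroazulen-4-one | CC(C)(C)[Si](C)(C)O[C@H]1CC(=O)[C@]23O[C@@H]3CC(C)C4(OCCO4)C[C@]12C
F8 | step 12 | 9,9-ethylenedioxy-6α-hydroxy-2β-(TBSO)-1β,8-dimethyl-5αH-hydroazulen-4-one | CC(C)(C)[Si](C)(C)O[C@H]1CC(=O)[C@H]2[C@H](O)CC(C)C3(OCCO3)C[C@]12C
F9 | step 16 | C8 phenylselenide of 23 | CC(=O)O[C@H]1C[C@](O)(C(C)C)[C@H]2[C@H](OC(=O)c3ccc(OC(C)=O)cc3)CC(C)([Se]c4ccccc4)C(=O)C[C@]12C
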